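The ten-membered carbocycle is closed last at C2–C3 (germacrane numbering), the central bond of the C10=C1–C2–C3–C4=C5 unit: C2 is the allylic CH2 beside the C1=C10 alkene (the later epoxide) and C3 the carbinol carbon beside the Z-C4=C5 alkene. In the precursor both carbons are electrophiles, a Z-enal carbonyl and a primary allylic bromide, on a chain that already carries the α-methylene lactone. Cp2TiCl reduces both, and the two allyl-stabilised radicals unite at the unsubstituted allyl terminus: one operation forms the ring and the C3 carbinol and keeps both alkene geometries. Mitsunobu esterifications then invert C3 and C8; the epoxide is introduced last.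

Key step: step 16

Remark: germacrane numbering (C1–C15) is used for the atoms of all intermediates; the five starting materials, including (R)-2-methylbutanoic acid, are taken as commercial.

Step 1
Reactants: 1 4-methylfuran-2(5H)-one
Product: 2 (Z)-4-hydroxy-N-methoxy-N,3-dimethylbut-2-enamide
Conditions: MeNH(OMe)·HCl, AlMe3, CH2Cl2, 0 °C to rt; aq. potassium sodium tartrate
Reagents that add atoms: N,O-dimethylhydroxylamine hydrochloride, CNOC.Cl
Why: Aminolysis of the lactone by the aluminium amide (Weinreb amide formation) opens the ring at the acyl carbon, so the Z geometry that the ring imposes on the trisubstituted alkene (future C4=C5, C3 and C6 cis) is carried into the open chain.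

Step 2
Reactants: 2 hydroxy Weinreb amide
Product: 3 (Z)-N-methoxy-N,3-dimethyl-4-(triethylsilyloxy)but-2-enamide
Conditions: Et3SiCl, imidazole, CH2Cl2, 0 °C
Reagents that add atoms: chlorotriethylsilane, CC[Si](Cl)(CC)CC
Why: Silyl ether formation at the primary alcohol stops relactonisation and installs the triethylsilyl group that step 13 later oxidises directly.

Step 3
Reactants: 3 silylated Weinreb amide
Product: 4 (Z)-5-methyl-6-(triethylsilyloxy)hexa-1,4-dien-3-one
Conditions: CH2=CHMgBr, THF, −78 to −20 °C; cold aq. NaHSO4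
Reagents that add atoms: vinylmagnesium bromide, C=C[Mg]Br
Why: Grignard addition to a Weinreb amide stops at the ketone through the chelated tetrahedral intermediate and gives the cross-conjugated dienone with the Z-alkene untouched.

Step 4
Reactants: 4 dienone
Product: 5 (3S,4Z)-5-methyl-6-(triethylsilyloxy)hexa-1,4-dien-3-ol
Conditions: (R)-2-methyl-CBS-oxazaborolidine (20 mol %), catecholborane, toluene, −78 °C
Reagents that add atoms: none
Why: Corey–Bakshi–Shibata reduction, in which the Z-trisubstituted alkenyl group should act as the large and the vinyl group as the small ketone substituent, so that the (R)-catalyst delivers hydride to the face that gives the 3S carbinol (the future C6).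

Step 5
Reactants: 5 (3S,4Z)-dienol; 6 2-(bromomethyl)acrylic acid
Product: 7 (3S,4Z)-5-methyl-6-(triethylsilyloxy)hexa-1,4-dien-3-yl 2-(bromomethyl)prop-2-enoate
Conditions: DCC, DMAP (5 mol %), CH2Cl2, −20 to 0 °C
Reagents that add atoms: none
Why: Steglich esterification acylates the secondary bis-allylic alcohol at oxygen, so the carbinol configuration is retained.

Step 6
Reactants: 7 acrylate ester
Product: 8 (5R)-3-(bromomethyl)-5-[(Z)-2-methyl-3-(triethylsilyloxy)prop-1-enyl]furan-2(5H)-one
Conditions: second-generation Hoveyda–Grubbs catalyst (5 mol %), toluene (5 mM), 80 °C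
Reagents that add atoms: none
Why: Ring-closing metathesis between the vinyl group and the acrylate closes the butenolide, the trisubstituted Z-alkene being too hindered to take part, and the stereocentre is not touched.

Step 7
Reactants: 9 tert-butyl(but-3-ynyloxy)dimethylsilane
Product: 11 (E)-5-(tert-butyldimethylsilyloxy)-3-methylpent-2-en-1-ol, via alkenyldimethylalane 10 (not isolated)
Conditions: AlMe3, Cp2ZrCl2 (25 mol %), CH2Cl2, 0 °C to rt; n-BuLi, then (CH2O)n, THF, −78 °C to rt
Reagents that add atoms: trimethylaluminium, C[Al](C)C; formaldehyde (from paraformaldehyde), C=O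
Why: Zirconium-catalysed carboalumination adds methyl and aluminium syn across the alkyne with aluminium at the terminal carbon, which fixes the E geometry of the future C1=C10 alkene, and the alkenylalanate is hydroxymethylated with retention.

Step 8
Reactants: 11 allylic alcohol
Product: 12 (E)-5-(tert-butyldimethylsilyloxy)-1-(tert-butyldiphenylsilyloxy)-3-methylpent-2-ene
Conditions: t-BuPh2SiCl, imidazole, CH2Cl2, rt
Reagents that add atoms: tert-butyl(chloro)diphenylsilane, CC(C)(C)[Si](Cl)(c1ccccc1)c1ccccc1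
Why: Silyl ether formation with the more robust TBDPS group differentiates the two primary oxygens.

Step 9
Reactants: 12 bis-silyl ether
Product: 13 (E)-5-(tert-butyldiphenylsilyloxy)-3-methylpent-3-en-1-ol
Conditions: PPTS (10 mol %), EtOH, rt
Reagents that add atoms: none
Why: Acid-catalysed alcoholysis removes the primary TBS ether selectively because the bulkier TBDPS ether is far more stable to acid.

Step 10
Reactants: 13 homoallylic alcohol
Product: 14 (E)-5-(tert-butyldiphenylsilyloxy)-3-methylpent-3-enal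
Conditions: Dess–Martin periodinane, NaHCO3, CH2Cl2, 0 °C; used crude
Reagents that add atoms: none
Why: Buffered Dess–Martin oxidation gives the β,γ-unsaturated aldehyde without moving the alkene into conjugation.

Step 11
Reactants: 8 butenolide bromide; 14 β,γ-unsaturated aldehyde
Product: 15 (4R,5R)-4-[(1S,3E)-5-(tert-butyldiphenylsilyloxy)-1-hydroxy-3-methylpent-3-enyl]-3-methylidene-5-[(Z)-2-methyl-3-(triethylsilyloxy)prop-1-enyl]oxolan-2-one
Conditions: Zn dust, THF–sat. aq. NH4Cl, 0 °C
Reagents that add atoms: none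
Why: Barbier-type allylation in which the allylzinc adds through its ring γ-carbon (C7) in a chair Zimmerman–Traxler transition state, anti to the C6 alkenyl group (trans-lactone, 7R) and, because the ring locks the allyl unit in the E-type geometry, with the anti relationship that should make C8 S, while the exocyclic methylene is formed at the same time.

Step 12
Reactants: 15 seco-lactone 8S-alcohol
Product: 16 (4R,5R)-4-[(1R,3E)-5-(tert-butyldiphenylsilyloxy)-1-(formyloxy)-3-methylpent-3-enyl]-3-methylidene-5-[(Z)-2-methyl-3-(triethylsilyloxy)prop-1-enyl]oxolan-2-one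
Conditions: PPh3, DIAD, HCO2H, THF, 0 °C to rt
Reagents that add atoms: formic acid, O=CO
Why: Mitsunobu reaction, in which SN2 displacement of the activated C8 oxygen by formate inverts C8 to the required R configuration and protects it in the same operation.

Step 13
Reactants: 16 formate with TES and TBDPS ethers
Product: 17 (4R,5R)-4-[(1R,3E)-5-(tert-butyldiphenylsilyloxy)-1-(formyloxy)-3-methylpent-3-enyl]-3-methylidene-5-[(Z)-2-methyl-3-oxoprop-1-enyl]oxolan-2-one
Conditions: (COCl)2, DMSO, CH2Cl2, −78 to −30 °C; Et3N, −78 to 0 °C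
Reagents that add atoms: none
Why: Swern conditions cleave the primary allylic triethylsilyl ether and oxidise it directly to the aldehyde, leaving the TBDPS ether and the formate intact and the Z geometry unchanged.

Step 14
Reactants: 17 Z-enal TBDPS ether
Product: 18 (4R,5R)-4-[(1R,3E)-1-(formyloxy)-5-hydroxy-3-methylpent-3-enyl]-3-methylidene-5-[(Z)-2-methyl-3-oxoprop-1-enyl]oxolan-2-one
Conditions: HF·pyridine, pyridine, THF, 0 °C to rt
Reagents that add atoms: none
Why: Fluoride-mediated desilylation under buffered conditions removes the TBDPS group without touching the formate, the enal or the α-methylene lactone.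

Step 15
Reactants: 18 hydroxy enal
Product: 19 (4R,5R)-4-[(1R,3E)-5-bromo-1-(formyloxy)-3-methylpent-3-enyl]-3-methylidene-5-[(Z)-2-methyl-3-oxoprop-1-enyl]oxolan-2-one
Conditions: NBS, Me2S, CH2Cl2, −20 to 0 °C
Reagents that add atoms: N-bromosuccinimide, O=C1CCC(=O)N1Br
Why: Corey–Kim-type bromination, in which the alkoxysulfonium salt of the allylic alcohol is displaced by bromide under neutral conditions, so the E geometry and the aldehyde survive.

Step 16
Reactants: 19 bromo enal
Product: 20 (3R,6R,7R,8R,1(10)E,4Z)-8-formyloxy-3-hydroxygermacra-1(10),4,11(13)-trien-12,6-olide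
Conditions: Cp2TiCl2 (3 equiv), Mn dust, THF, rt; slow addition of 19 (final 2 mM); aq. NaH2PO4
Reagents that add atoms: none
Why: Proposed new method: two equivalents of Cp2TiCl (trivalent titanium) abstract the bromine from C2 and bind the enal oxygen, giving an allyl radical (or its allyltitanium) and a titanoxy-substituted allyl radical at C3 that combine at the unsubstituted allyl terminus C2, and hydrolysis gives the homoallylic alcohol; the closest known reaction type is the intermolecular titanocene-mediated Barbier-type α-prenylation of conjugated aldehydes by γ,γ-disubstituted allylic bromides, whose use to close a ten-membered carbocycle has not been shown. The ring closes by union of the two chain termini C2 and C3 (coupling at the α-terminus of the allyl unit), the eight-membered alternative through the fully substituted terminus C10 being disfavoured sterically. The only new stereocentre, C3, should be controlled by C6: allylic 1,3-strain holds H6 in the plane of the Z-alkene, so the tether through C7 reaches the C3 face syn to C7, and the bulky Cp2ClTi–O group stays s-trans (pointing outward), which leads to 3R. The step needs α- over γ-regioselectivity (secured by the conjugated aldehyde and by the substitution at C10), retention of both alkene geometries (allyl radicals invert slowly on this time scale) and chemoselectivity against the α-methylene lactone and the formate (Cp2TiCl does not reduce isolated enoates or esters). Slow addition at high dilution should suppress pinacol and Wurtz-type dimers.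

Step 17
Reactants: 20 macrocyclic 3R-alcohol; 21 (R)-2-methylbutanoic acid
Product: 22 (3S,6R,7R,8R,1(10)E,4Z)-8-formyloxy-3-[(R)-2-methylbutanoyloxy]germacra-1(10),4,11(13)-trien-12,6-olide
Conditions: PPh3, DIAD, toluene, 0 °C to rt
Reagents that add atoms: none
Why: Mitsunobu esterification, in which SN2 attack of the carboxylate on the activated allylic C3 oxygen inverts C3 from R to the required S, while the α-stereocentre of the acid is safe because the carboxylate acts only as the nucleophile.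

Step 18
Reactants: 22 formate ester
Product: 23 (3S,6R,7R,8R,1(10)E,4Z)-8-hydroxy-3-[(R)-2-methylbutanoyloxy]germacra-1(10),4,11(13)-trien-12,6-olide
Conditions: KHCO3, MeOH–H2O, 0 °C
Reagents that add atoms: none
Why: Chemoselective solvolysis, since a formate is cleaved by bicarbonate far faster than the hindered secondary ester or the lactone, which frees the C8 hydroxyl with retention.

Step 19
Reactants: 24 methyl (Z)-2-methylbut-2-enoate (methyl angelate)
Product: 25 (Z)-2-methylbut-2-en-1-ol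
Conditions: i-Bu2AlH, CH2Cl2, −78 °C; aq. potassium sodium tartrate
Reagents that add atoms: none
Why: Hydride reduction of the conjugated ester in a 1,2-fashion gives the allylic alcohol with the Z geometry retained.

Step 20
Reactants: 25 (Z)-allylic alcohol
Product: 26 [(2S,3R)-2,3-dimethyloxiran-2-yl]methanol
Conditions: Ti(OiPr)4 (10 mol %), L-(+)-diethyl tartrate (12 mol %), t-BuOOH, 4 Å MS, CH2Cl2, −20 °C
Reagents that add atoms: tert-butyl hydroperoxide, CC(C)(C)OO
Why: Sharpless asymmetric epoxidation, in which the L-(+)-tartrate complex delivers oxygen to the alkene face that gives the 2S,3R epoxy alcohol and the Z geometry becomes the cis relationship of the hydroxymethyl and C3 methyl groups.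

Step 21
Reactants: 26 epoxy alcohol
Product: 27 (2R,3R)-2,3-dimethyloxirane-2-carboxylic acid
Conditions: RuCl3·xH2O (2 mol %), NaIO4, CCl4–MeCN–H2O, rt
Reagents that add atoms: sodium periodate, [Na+].[O-]I(=O)(=O)=O; water, O
Why: Catalytic ruthenium tetroxide oxidation takes the primary alcohol to the carboxylic acid without opening the epoxide, and the descriptor at C2 changes to R only through the change in substituent priority.

Step 22
Reactants: 27 epoxy acid; 23 macrocyclic 8R-alcohol
Product: 29 (3S,6R,7R,8R,1(10)E,4Z)-8-[(2R,3R)-2,3-dimethyloxirane-2-carbonyloxy]-3-[(R)-2-methylbutanoyloxy]germacra-1(10),4,11(13)-trien-12,6-olide, via mixed anhydride 28 (not isolated)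
Conditions: 2,4,6-trichlorobenzoyl chloride, Et3N, toluene, rt; then 23, DMAP, rt
Reagents that add atoms: none
Why: Yamaguchi esterification, in which the mixed anhydride transfers the hindered epoxy acyl group via DMAP to the C8 oxygen, so C8 and both epoxide stereocentres are retained.

Step 23
Reactants: 29 diene diester
Product: 30 (1R,3S,6R,7R,8R,10R,4Z)-8-[(2R,3R)-2,3-dimethyloxirane-2-carbonyloxy]-1,10-epoxy-3-[(R)-2-methylbutanoyloxy]germacra-4,11(13)-dien-12,6-olide (the target)
Conditions: mCPBA, NaHCO3, CH2Cl2, 0 °C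
Reagents that add atoms: 3-chloroperbenzoic acid, O=C(OO)c1cccc(Cl)c1
Why: Prilezhaev epoxidation, in which the electron-rich, strained E-C1=C10 alkene should react in preference to the C4=C5 alkene (deactivated by two allylic acyloxy groups) and the conjugated methylene, and attack on the exposed outer face should give the 1R,10R (1β,10α) trans-epoxide.

Compound list

1 | 4-methylfuran-2(5H)-one | CC1=CC(=O)OC1 | starting material
2 | (Z)-4-hydroxy-N-methoxy-N,3-dimethylbut-2-enamide | CON(C)C(=O)/C=C(/C)CO | intermediate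
3 | (Z)-N-methoxy-N,3-dimethyl-4-(triethylsilyloxy)but-2-enamide | CON(C)C(=O)/C=C(/C)CO[Si](CC)(CC)CC | intermediate
4 | (Z)-5-methyl-6-(triethylsilyloxy)hexa-1,4-dien-3-one | C=CC(=O)/C=C(/C)CO[Si](CC)(CC)CC | intermediate
5 | (3S,4Z)-5-methyl-6-(triethylsilyloxy)hexa-1,4-dien-3-ol | C=C[C@H](O)/C=C(/C)CO[Si](CC)(CC)CC | intermediate
6 | 2-(bromomethyl)acrylic acid | C=C(CBr)C(=O)O | starting material
7 | (3S,4Z)-5-methyl-6-(triethylsilyloxy)hexa-1,4-dien-3-yl 2-(bromomethyl)prop-2-enoate | C=C(CBr)C(=O)O[C@@H](C=C)/C=C(/C)CO[Si](CC)(CC)CC | intermediate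
8 | (5R)-3-(bromomethyl)-5-[(Z)-2-methyl-3-(triethylsilyloxy)prop-1-enyl]furan-2(5H)-one | O=C1O[C@H](/C=C(/C)CO[Si](CC)(CC)CC)C=C1CBr | intermediate
9 | tert-butyl(but-3-ynyloxy)dimethylsilane | C#CCCO[Si](C)(C)C(C)(C)C | starting material
10 | (E)-[4-(tert-butyldimethylsilyloxy)-2-methylbut-1-enyl]dimethylalane | C[Al](C)/C=C(\C)CCO[Si](C)(C)C(C)(C)C | intermediate
11 | (E)-5-(tert-butyldimethylsilyloxy)-3-methylpent-2-en-1-ol | OC/C=C(\C)CCO[Si](C)(C)C(C)(C)C | intermediate
12 | (E)-5-(tert-butyldimethylsilyloxy)-1-(tert-butyldiphenylsilyloxy)-3-methylpent-2-ene | CC(C)(C)[Si](C)(C)OCC/C(C)=C/CO[Si](c1ccccc1)(c1ccccc1)C(C)(C)C | intermediate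
13 | (E)-5-(tert-butyldiphenylsilyloxy)-3-methylpent-3-en-1-ol | OCC/C(C)=C/CO[Si](c1ccccc1)(c1ccccc1)C(C)(C)C | intermediate
14 | (E)-5-(tert-butyldiphenylsilyloxy)-3-methylpent-3-enal | O=CC/C(C)=C/CO[Si](c1ccccc1)(c1ccccc1)C(C)(C)C | intermediate
15 | (4R,5R)-4-[(1S,3E)-5-(tert-butyldiphenylsilyloxy)-1-hydroxy-3-methylpent-3-enyl]-3-methylidene-5-[(Z)-2-methyl-3-(triethylsilyloxy)prop-1-enyl]oxolan-2-one | C=C1C(=O)O[C@H](/C=C(/C)CO[Si](CC)(CC)CC)[C@H]1[C@@H](O)C/C(C)=C/CO[Si](c1ccccc1)(c1ccccc1)C(C)(C)C | intermediate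
16 | (4R,5R)-4-[(1R,3E)-5-(tert-butyldiphenylsilyloxy)-1-(formyloxy)-3-methylpent-3-enyl]-3-methylidene-5-[(Z)-2-methyl-3-(triethylsilyloxy)prop-1-enyl]oxolan-2-one | C=C1C(=O)O[C@H](/C=C(/C)CO[Si](CC)(CC)CC)[C@H]1[C@H](OC=O)C/C(C)=C/CO[Si](c1ccccc1)(c1ccccc1)C(C)(C)C | intermediate
17 | (4R,5R)-4-[(1R,3E)-5-(tert-butyldiphenylsilyloxy)-1-(formyloxy)-3-methylpent-3-enyl]-3-methylidene-5-[(Z)-2-methyl-3-oxoprop-1-enyl]oxolan-2-one | C=C1C(=O)O[C@H](/C=C(/C)C=O)[C@H]1[C@H](OC=O)C/C(C)=C/CO[Si](c1ccccc1)(c1ccccc1)C(C)(C)C | intermediate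
18 | (4R,5R)-4-[(1R,3E)-1-(formyloxy)-5-hydroxy-3-methylpent-3-enyl]-3-methylidene-5-[(Z)-2-methyl-3-oxoprop-1-enyl]oxolan-2-one | C=C1C(=O)O[C@H](/C=C(/C)C=O)[C@H]1[C@H](OC=O)C/C(C)=C/CO | intermediate
19 | (4R,5R)-4-[(1R,3E)-5-bromo-1-(formyloxy)-3-methylpent-3-enyl]-3-methylidene-5-[(Z)-2-methyl-3-oxoprop-1-enyl]oxolan-2-one | C=C1C(=O)O[C@H](/C=C(/C)C=O)[C@H]1[C@H](OC=O)C/C(C)=C/CBr | intermediate
20 | (3R,6R,7R,8R,1(10)E,4Z)-8-formyloxy-3-hydroxygermacra-1(10),4,11(13)-trien-12,6-olide | C=C1C(=O)O[C@@H]2/C=C(/C)[C@H](O)C/C=C(\C)C[C@@H](OC=O)[C@@H]12 | intermediate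
21 | (R)-2-methylbutanoic acid | CC[C@@H](C)C(=O)O | starting material
22 | (3S,6R,7R,8R,1(10)E,4Z)-8-formyloxy-3-[(R)-2-methylbutanoyloxy]germacra-1(10),4,11(13)-trien-12,6-olide | C=C1C(=O)O[C@@H]2/C=C(/C)[C@@H](OC(=O)[C@H](C)CC)C/C=C(\C)C[C@@H](OC=O)[C@@H]12 | intermediate
23 | (3S,6R,7R,8R,1(10)E,4Z)-8-hydroxy-3-[(R)-2-methylbutanoyloxy]germacra-1(10),4,11(13)-trien-12,6-olide | C=C1C(=O)O[C@@H]2/C=C(/C)[C@@H](OC(=O)[C@H](C)CC)C/C=C(\C)C[C@@H](O)[C@@H]12 | intermediate
24 | methyl (Z)-2-methylbut-2-enoate | C/C=C(/C)C(=O)OC | starting material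
25 | (Z)-2-methylbut-2-en-1-ol | C/C=C(/C)CO | intermediate
26 | [(2S,3R)-2,3-dimethyloxiran-2-yl]methanol | OC[C@]1(C)O[C@@H]1C | intermediate
27 | (2R,3R)-2,3-dimethyloxirane-2-carboxylic acid | O=C(O)[C@]1(C)O[C@@H]1C | intermediate
28 | (2R,3R)-2,3-dimethyloxirane-2-carboxylic 2,4,6-trichlorobenzoic anhydride | O=C(OC(=O)c1c(Cl)cc(Cl)cc1Cl)[C@]1(C)O[C@@H]1C | intermediate
29 | (3S,6R,7R,8R,1(10)E,4Z)-8-[(2R,3R)-2,3-dimethyloxirane-2-carbonyloxy]-3-[(R)-2-methylbutanoyloxy]germacra-1(10),4,11(13)-trien-12,6-olide | C=C1C(=O)O[C@@H]2/C=C(/C)[C@@H](OC(=O)[C@H](C)CC)C/C=C(\C)C[C@@H](OC(=O)[C@]3(C)O[C@@H]3C)[C@@H]12 | intermediate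
30 | (1R,3S,6R,7R,8R,10R,4Z)-8-[(2R,3R)-2,3-dimethyloxirane-2-carbonyloxy]-1,10-epoxy-3-[(R)-2-methylbutanoyloxy]germacra-4,11(13)-dien-12,6-olide | C=C1C(=O)O[C@@H]2/C=C(/C)[C@@H](OC(=O)[C@H](C)CC)C[C@H]3O[C@]3(C)C[C@@H](OC(=O)[C@]3(C)O[C@@H]3C)[C@@H]12 | target

Total step count: 23. Longest linear sequence: 16 steps (steps 1–6, 11–18, 22 and 23).

Steps most likely to fail

1. Step 16 (ring closure). What may go wrong: reduction of the allyl radical to an allyltitanium that is simply protonated, coupling through the substituted terminus C10 to an eight-membered ring, addition of either radical to the α-methylene lactone, Z/E scrambling of the delocalised titanoxy radical, and intermolecular pinacol or Wurtz-type coupling. The fallback uses known reactions only: the C2–C3 bond is made between two molecules by the titanocene-catalysed α-allylation in its established intermolecular form, and the ring is closed at C7–C8 by an intramolecular Barbier allylation. It sets out from 5 and 11 and comes back at 22. Alcohol 11 is converted (NBS, Me2S) into (E)-[(5-bromo-3-methylpent-3-enyl)oxy](tert-butyl)dimethylsilane F1. Dienol 5 is protected (NaH, 4-methoxybenzyl chloride) as (3S,4Z)-3-(4-methoxybenzyloxy)-5-methyl-6-(triethylsilyloxy)hexa-1,4-diene F2 and oxidised under the conditions of step 13 to (2Z,4S)-4-(4-methoxybenzyloxy)-2-methylhexa-2,5-dienal F3. Coupling of F3 with F1 (Cp2TiCl2 cat., Mn dust, Me3SiCl, 2,4,6-collidine, THF) should give (3S,4Z,8E)-11-(tert-butyldimethylsilyloxy)-3-(4-methoxybenzyloxy)-5,9-dimethylundeca-1,4,8-trien-6-ol F4 as both C6 epimers. These are funnelled by MnO2 into (3S,4Z,8E)-11-(tert-butyldimethylsilyloxy)-3-(4-methoxybenzyloxy)-5,9-dimethylundeca-1,4,8-trien-6-one F5 and by (R)-CBS/catecholborane reduction into (3S,4Z,6S,8E)-11-(tert-butyldimethylsilyloxy)-3-(4-methoxybenzyloxy)-5,9-dimethylundeca-1,4,8-trien-6-ol F6. Acylation with 21 (DIC, DMAP) gives (3S,4Z,6S,8E)-11-(tert-butyldimethylsilyloxy)-3-(4-methoxybenzyloxy)-5,9-dimethylundeca-1,4,8-trien-6-yl (R)-2-methylbutanoate F7, and DDQ frees (3S,4Z,6S,8E)-11-(tert-butyldimethylsilyloxy)-3-hydroxy-5,9-dimethylundeca-1,4,8-trien-6-yl (R)-2-methylbutanoate F8. The conditions of steps 5 and 6 then give (3S,4Z,6S,8E)-11-(tert-butyldimethylsilyloxy)-5,9-dimethyl-6-[(R)-2-methylbutanoyloxy]undeca-1,4,8-trien-3-yl 2-(bromomethyl)prop-2-enoate F9 and (1Z,3S,5E)-1-[(2R)-4-(bromomethyl)-5-oxo-2,5-dihydrofuran-2-yl]-8-(tert-butyldimethylsilyloxy)-2,6-dimethylocta-1,5-dien-3-yl (R)-2-methylbutanoate F10. HF·pyridine gives (1Z,3S,5E)-1-[(2R)-4-(bromomethyl)-5-oxo-2,5-dihydrofuran-2-yl]-8-hydroxy-2,6-dimethylocta-1,5-dien-3-yl (R)-2-methylbutanoate F11, and Dess–Martin oxidation gives (1Z,3S,5E)-1-[(2R)-4-(bromomethyl)-5-oxo-2,5-dihydrofuran-2-yl]-2,6-dimethyl-8-oxoocta-1,5-dien-3-yl (R)-2-methylbutanoate F12. Zinc-mediated Barbier allylation at high dilution (THF–aq. NH4Cl) should close the ring at C7–C8, with the same sense of induction as in step 11, to (3S,6R,7R,8S,1(10)E,4Z)-8-hydroxy-3-[(R)-2-methylbutanoyloxy]germacra-1(10),4,11(13)-trien-12,6-olide F13, which the conditions of step 12 convert into 22.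

2. Step 17 (Mitsunobu esterification at C3). What may go wrong: ionisation of the allylic oxyphosphonium salt with loss of stereochemical integrity or SN2′ attack at C5, and elimination to a diene; the step also rests on the 3R outcome predicted for step 16. The fallback sets out from 20 and comes back at 22. MnO2 oxidises 20 to (6R,7R,8R,1(10)E,4Z)-8-formyloxy-3-oxogermacra-1(10),4,11(13)-trien-12,6-olide F14. (R)-CBS/catecholborane reduction under reagent control should give (3S,6R,7R,8R,1(10)E,4Z)-8-formyloxy-3-hydroxygermacra-1(10),4,11(13)-trien-12,6-olide F15, and acylation with 21 (DIC, DMAP, retention) gives 22. The same acylation is used directly if step 16 should deliver the 3S-alcohol instead of 20.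

3. Step 4 (CBS reduction). What may go wrong: poor discrimination between the two alkenyl substituents of the dienone, which would lower the enantiomeric purity of every later stereocentre, and hydroboration of the vinyl group. The fallback sets out from 4 and comes back at 5. Luche reduction (NaBH4, CeCl3, MeOH) gives racemic (Z)-5-methyl-6-(triethylsilyloxy)hexa-1,4-dien-3-ol F16. Kinetic resolution with Candida antarctica lipase B and vinyl acetate should acetylate the R enantiomer to (3R,4Z)-5-methyl-6-(triethylsilyloxy)hexa-1,4-dien-3-yl acetate F17 and leave 5.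

Further compounds

F1 | step 16 | (E)-[(5-bromo-3-methylpent-3-enyl)oxy](tert-butyl)dimethylsilane | BrC/C=C(\C)CCO[Si](C)(C)C(C)(C)C
F2 | step 16 | (3S,4Z)-3-(4-methoxybenzyloxy)-5-methyl-6-(triethylsilyloxy)hexa-1,4-diene | C=C[C@H](OCc1ccc(OC)cc1)/C=C(/C)CO[Si](CC)(CC)CC
F3 | step 16 | (2Z,4S)-4-(4-methoxybenzyloxy)-2-methylhexa-2,5-dienal | C=C[C@H](OCc1ccc(OC)cc1)/C=C(/C)C=O
F4 | step 16 | (3S,4Z,8E)-11-(tert-butyldimethylsilyloxy)-3-(4-methoxybenzyloxy)-5,9-dimethylundeca-1,4,8-trien-6-ol (both C6 epimers) | C=C[C@H](OCc1ccc(OC)cc1)/C=C(/C)C(O)C/C=C(\C)CCO[Si](C)(C)C(C)(C)C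
F5 | step 16 | (3S,4Z,8E)-11-(tert-butyldimethylsilyloxy)-3-(4-methoxybenzyloxy)-5,9-dimethylundeca-1,4,8-trien-6-one | C=C[C@H](OCc1ccc(OC)cc1)/C=C(/C)C(=O)C/C=C(\C)CCO[Si](C)(C)C(C)(C)C
F6 | step 16 | (3S,4Z,6S,8E)-11-(tert-butyldimethylsilyloxy)-3-(4-methoxybenzyloxy)-5,9-dimethylundeca-1,4,8-trien-6-ol | C=C[C@H](OCc1ccc(OC)cc1)/C=C(/C)[C@@H](O)C/C=C(\C)CCO[Si](C)(C)C(C)(C)C
F7 | step 16 | (3S,4Z,6S,8E)-11-(tert-butyldimethylsilyloxy)-3-(4-methoxybenzyloxy)-5,9-dimethylundeca-1,4,8-trien-6-yl (R)-2-methylbutanoate | C=C[C@H](OCc1ccc(OC)cc1)/C=C(/C)[C@@H](OC(=O)[C@H](C)CC)C/C=C(\C)CCO[Si](C)(C)C(C)(C)C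
F8 | step 16 | (3S,4Z,6S,8E)-11-(tert-butyldimethylsilyloxy)-3-hydroxy-5,9-dimethylundeca-1,4,8-trien-6-yl (R)-2-methylbutanoate | C=C[C@H](O)/C=C(/C)[C@@H](OC(=O)[C@H](C)CC)C/C=C(\C)CCO[Si](C)(C)C(C)(C)C
F9 | step 16 | (3S,4Z,6S,8E)-11-(tert-butyldimethylsilyloxy)-5,9-dimethyl-6-[(R)-2-methylbutanoyloxy]undeca-1,4,8-trien-3-yl 2-(bromomethyl)prop-2-enoate | C=C(CBr)C(=O)O[C@@H](C=C)/C=C(/C)[C@@H](OC(=O)[C@H](C)CC)C/C=C(\C)CCO[Si](C)(C)C(C)(C)C
F10 | step 16 | (1Z,3S,5E)-1-[(2R)-4-(bromomethyl)-5-oxo-2,5-dihydrofuran-2-yl]-8-(tert-butyldimethylsilyloxy)-2,6-dimethylocta-1,5-dien-3-yl (R)-2-methylbutanoate | O=C1O[C@H](/C=C(/C)[C@@H](OC(=O)[C@H](C)CC)C/C=C(\C)CCO[Si](C)(C)C(C)(C)C)C=C1CBr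
F11 | step 16 | (1Z,3S,5E)-1-[(2R)-4-(bromomethyl)-5-oxo-2,5-dihydrofuran-2-yl]-8-hydroxy-2,6-dimethylocta-1,5-dien-3-yl (R)-2-methylbutanoate | O=C1O[C@H](/C=C(/C)[C@@H](OC(=O)[C@H](C)CC)C/C=C(\C)CCO)C=C1CBr
F12 | step 16 | (1Z,3S,5E)-1-[(2R)-4-(bromomethyl)-5-oxo-2,5-dihydrofuran-2-yl]-2,6-dimethyl-8-oxoocta-1,5-dien-3-yl (R)-2-methylbutanoate | O=C1O[C@H](/C=C(/C)[C@@H](OC(=O)[C@H](C)CC)C/C=C(\C)CC=O)C=C1CBr
F13 | step 16 | (3S,6R,7R,8S,1(10)E,4Z)-8-hydroxy-3-[(R)-2-methylbutanoyloxy]germacra-1(10),4,11(13)-trien-12,6-olide | C=C1C(=O)O[C@@H]2/C=C(/C)[C@@H](OC(=O)[C@H](C)CC)C/C=C(\C)C[C@H](O)[C@@H]12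
F14 | step 17 | (6R,7R,8R,1(10)E,4Z)-8-formyloxy-3-oxogermacra-1(10),4,11(13)-trien-12,6-olide | C=C1C(=O)O[C@@H]2/C=C(/C)C(=O)C/C=C(\C)C[C@@H](OC=O)[C@@H]12
F15 | step 17 | (3S,6R,7R,8R,1(10)E,4Z)-8-formyloxy-3-hydroxygermacra-1(10),4,11(13)-trien-12,6-olide | C=C1C(=O)O[C@@H]2/C=C(/C)[C@@H](O)C/C=C(\C)C[C@@H](OC=O)[C@@H]12
F16 | step 4 | racemic (Z)-5-methyl-6-(triethylsilyloxy)hexa-1,4-dien-3-ol | C=CC(O)/C=C(/C)CO[Si](CC)(CC)CC
F17 | step 4 | (3R,4Z)-5-methyl-6-(triethylsilyloxy)hexa-1,4-dien-3-yl acetate | C=C[C@@H](OC(C)=O)/C=C(/C)CO[Si](CC)(CC)CC
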